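What held still in the gamma run, within the scatter of the readings, was a ratio: two mirror-image substrates, charged as a racemate, react with reagent on a single-handed free catalyst, while a racemization catalyst exchanges them, and left-handed product stood to right-handed product at 3.71 at 0.500 h and 3.22 at 3.00 h. I summed the five gamma readings of each product and got 3.15; this reading of left-handed product formed per right-handed product, a selectivity factor, I called the split. While the two substrates stand equal and the split holds, the product's excess stays frozen at the split less one, over the split plus one, which here made 51.8%.

all flasks: free catalyst 1 mol%; racemization catalyst 0.2 mol%
- epsilon: left-handed substrate 0.20 M; right-handed substrate 0.20 M; reagent 3 equiv; added ligand 5 mM; the very flask that is asked about, followed so far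
- gamma: left-handed substrate 0.40 M; right-handed substrate 0.40 M; reagent 3 equiv; added ligand 5 mM; run made earlier
- flask: left-handed substrate 0.20 M; right-handed substrate 0.20 M; reagent 3.00 equiv; added ligand 5.0 mM; time 4.0 h

- epsilon (time / min: left-handed product / %, right-handed product / %): 4.00: 3, 5; 8.00: 0, 2; 12.0: 2, 4; 15.0: 0, 2; 20.0: 1, 4
- gamma (time / h: left-handed product / %, right-handed product / %): 0.500: 26, 7; 1.00: 39, 10; 1.50: 47, 17; 2.50: 57, 20; 3.00: 58, 18

(each reading ± 2 percentage points)

- left-handed product and right-handed product together, in percent of the left-handed substrate and right-handed substrate charged together, at 4.0 h
- excess of left-handed product over right-handed product in the product at 4.0 h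
- whether the exchange between left-handed substrate and right-handed substrate keeps pace with the reaction: how far the product's excess at 4.0 h gets from its value without exchange to its value with instant exchange (above 80% keeps pace, below 20% hardly takes part, else lags behind)

- free catalyst is single-handed; left-handed substrate and right-handed substrate are mirror images of each other, charged as a racemate, each of them at the stated concentration
- an excess is the difference of the two amounts in percent of their sum
- an excess is below zero if the other one leads

In the first instants of this flask, whose opening is the epsilon run, 2.00 mM of free catalyst met 5.0 mM of added ligand, where gamma had 4.00 mM against 5 mM. The substrates together, at 0.400 M, were the limiting reagent, with 0.600 M of reagent. Epsilon showed 5.00% of product at 20.0 min, and gamma 33.0% at 0.500 h, so by these two readings gamma formed product 4.40 times as fast, in percent of its charge. These few small readings were too rough for me to commit to a yield. Right-handed product led epsilon by 2.2 percentage points on average, but the epsilon amounts, at 5% and below, are of the size of the scatter of 2 points, while gamma's, at 7% and above, stand higher, so I kept the split.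

In the middle of this flask, going by the split, left-handed substrate is taken 3.15 times as fast as right-handed substrate, so the two stay equal only while exchange refills it. Gamma reached a reading of 58% of left-handed product, above the 50.0% of the charge that was left-handed substrate, so exchange ran there. This flask has half of gamma's racemization catalyst, 0.400 mM against 0.800 mM, yet by the two readings above its reaction ran slower than gamma's by more than that. For the end I therefore expected an excess of 51.8% with the exchange keeping pace, and the ratio of the two products was the thing to watch.

The forecast gave 48% of product, an excess of −49% and an exchange that lags behind, saying: “Its selectivity also appears inverted”. There I differed from it in the sign of the excess.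

The flask gave 32.9% of product and an excess of 52.3%, and the exchange keeps pace, getting 98% of the way to instant exchange. At 4.00 h the excess of right-handed substrate among what was left stood at 0.415%. With the two substrates that close, the split divides the product into 25.0% of left-handed product, and the flask held 25.1%.

    reagent + free catalyst + left-handed substrate → free catalyst + left-handed product (k = 32.0 M⁻² min⁻¹)
    reagent + free catalyst + right-handed substrate → free catalyst + right-handed product (k = 10.0 M⁻² min⁻¹)
    left-handed substrate + racemization catalyst ⇌ right-handed substrate + racemization catalyst, rate k3*[racemization catalyst]*[left-handed substrate] forward; the back reaction follows from the equilibrium constant (k = 2800 M⁻¹ min⁻¹)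
    reagent + racemization catalyst → spent catalyst (k = 0.0200 M⁻¹ min⁻¹)
    free catalyst + added ligand ⇌ idle complex, settled at all times (K = 3900 M⁻¹)

For the neighbour charged with 2.5 mol% of free catalyst, the split again gives an excess of 51.8%, and 63.8% of left-handed product out of its 84.1% of product. The neighbour gave an excess of 52.1% and 64.0% of left-handed product.

(The earlier runs and the new flask were generated by integration with constants of no real substance, noise included.)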